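# Proposed total synthesis of CNP0335239.1 by an intramolecular vinylketene–alkene [2+2] cycloaddition

Locants are those of tricyclo[5.4.0.0^2,8]undecane, which coincide with longipinane numbering: C1 and C8 are the cyclobutane CH groups, C2 the quaternary C–CH3, C7 the cyclobutane CH bonded to C6, C9–C10–C11 the three-carbon bridge, and C3–C6 the four-carbon chain.

## The problem

- The target 28 is a bicyclo[3.1.1]heptenone: a cyclobutane C1–C2–C8–C7 spanned by C9–C10–C11. Its two one-carbon bridges C2 and C7 are tied together by the chain C3–C4–C5–C6, which closes a seven-membered ring.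
- There are six stereocentres. C1, C2, C7 and C8 belong to the cage, and their relative configuration is imposed by the ring system, because the C3–C6 chain can only span the face of the cyclobutane turned away from C9–C11. For these four centres only the absolute sense has to be controlled.
- C3 and C5 carry the two esters, trans to each other on the seven-membered ring, and must be set relative to the cage. C3 can be made early in an acyclic precursor and then steers the cage. C5 is best set late from C3, because the cage itself hardly distinguishes the two faces of a C5 carbonyl.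
- Both carbinols are neopentyl-like (next to quaternary C2 and C6), so the two hindered hydroxyls of a 3,5-diol could not be acylated selectively. The two different esters must be introduced by a reaction that tells the oxygens apart.
- Fragile features are the 1,3-diol diester (acyl migration, β-elimination when either carbon is a ketone), the enone, and, before the enone exists, the vinylcyclobutane. Like a pinene, the vinylcyclobutane opens under acid and after radical addition to the alkene.
- The key step rests on three features. C7 is a cyclobutane carbon that can be carried as a carbonyl. C2 bears a methyl and the C3 chain exactly as the distal E-trisubstituted alkene of an 8-oxygenated geranic acid does. C8 and C9 with its methyl are the α- and β-carbons of that acid. A vinylketene C7=C8–C9(=CH2) can therefore add across C1=C2.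

## Retrosynthesis

**Esters and C5.** In 28 the C5–O acyl bond is cut first, giving hydroxy ester 26 and acid chloride 27. In 26 the C3–O acyl bond and the C5–H bond are cut together, giving β-hydroxy ketone 23 and aldehyde 24 (Evans–Tishchenko reduction). Against acylation of a 3,5-diol, this cut makes C5 from C3 by intramolecular hydride delivery (trans), puts the senecioate on the directing oxygen, and leaves only one free hydroxyl for 27. The forward reaction must deliver hydride to the C5 face syn to O3 and spare the C11 enone.

**C11 oxygen.** Alcohol 23 comes from silyl ether 22, and the C11 carbonyl of 22 is removed to give alkene 21. Carrying the C11 oxygen from the start would put a second allylic oxygen on the alkene that must act as the nucleophile in the key step. Late allylic oxidation has the α-pinene to verbenone analogy and needs only selectivity for the one ring methylene.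

**C7 hydrogen.** The C7–H of 21 is traced to the tertiary alcohol 19 through methyl oxalate 20. The hydroxyl is the price of closing the seven-membered ring by carbonyl addition. It has no β-hydrogen to eliminate (C6 is quaternary, C1 and C8 are bridgeheads), so radical C–O cleavage is required, with hydrogen transfer faster than rearrangement of the C7 radical.

**Seven-membered ring.** In 19 the C6–C7 bond is cut, giving bicyclic diketone 17. This cut uses the carbonyl that the ketene cycloaddition leaves at C7. The enolate must form at C6 and not at C4, since a C4 enolate would close a five-membered ring onto C7 or expel the C3 silyloxy group. For that reason C6 carries a benzoyloxy group in 17, which SmI2 removes to give enolate 18 at that carbon only. This replaces the regiochemically unsafe bromination of an isopropyl ketone in the presence of alkenes.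

**Alkene position.** Ketone 17 is the endocyclic isomer of the cycloadduct 16. The shift is placed here so that the later tin hydride step does not meet an exocyclic vinylcyclobutane.

**Cage.** In 16 the bonds C1–C7 and C2–C8 are cut together, giving vinylketene 15 and its precursor, acid chloride 14. Both rings of the bicyclo[3.1.1]heptanone and three stereocentres arise at once, and the precursor is an open chain with a single stereocentre. The forward reaction must give the crossed regiochemistry, add suprafacially to the E alkene, and choose the alkene face with respect to C3.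

**Functional groups.** Acid chloride 14 comes from acid 13, aldehyde 12 and allylic alcohol 11; 11 comes from acetate 10, the silyl ether of aldol 9. These are oxidation-level and protecting-group changes at the far end of the chain.

**C3–C4.** Aldol 9 is cut between C3 and C4 into methyl ketone 3 and enal 6, joined through boron enolate 7 and aldolate 8. Ketone 3 has a single enolisable position, and the aldol sets C3 under reagent control. A cut between C2 and C3 would instead need a chiral β-keto aldehyde.

**Starting materials.** Enal 6 comes from geranyl acetate 4 through allylic alcohol 5. Ketone 3 comes from hydroxy ketone 1 and benzoyl chloride 2.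

## Roads not taken

**Alternative 1: chiral-pool cage and hydroxyl-directed methyl C–H silylation.**
- Cut: a C–H bond of one of the two geminal methyl groups on C2 of a chrysanthenone.
- Forward: (1S,5S)-verbenone A1 would be photoisomerised to the chrysanthenone enantiomer A2 and the C7 ketone reduced. The diethylhydrosilyl ether would then undergo dehydrogenative silylation of the methyl C–H bond facing the C7–O bond (a rhodium catalyst such as [Rh(cod)Cl]2 with a bisphosphine). This closes oxasilinane A3 and makes C2 stereogenic.
- Merits: the absolute configuration of the cage comes from the chiral pool, so the facial question of the chosen plan does not arise. The oxygen on C7 reaches only the methyl that must become C3.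
- Weak points: the photochemical 1,3-shift linking A1 and A2 runs through a ketene/diradical manifold that can also interconvert the enantiomers of A2, so optical purity is at risk. After A3, C3 is only a CH2–O group. C4, C5 and C6 must still be attached, C3 made stereogenic next to a quaternary carbon, C7 reoxidised, and the C6–C7 bond closed with the same hydroxyl removal as here.
- Comparison: Alternative 1 is better in cage control. The chosen plan sets against it that all carbons of the seven-membered ring and the C3 stereocentre are in place before the cage forms, which saves steps after the key step.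

**Alternative 2: decarboxylative radical closure of the seven-membered ring.**
- Cut: C5–C6.
- Forward: cathodic reduction (zinc sacrificial anode) of the N-hydroxyphthalimide ester A4 releases CO2 and a tertiary C6 radical. It adds 7-endo to C5 of the β-alkoxyvinyl ketone on C2 and gives diketone A5.
- Merits: a radical tolerates the congestion at quaternary C6 better than a fully substituted enolate does. C7 is a CH from the outset, so the two deoxygenation steps of the chosen plan are not needed, and in this respect Alternative 2 is better.
- Weak points: the radical must attack the oxygen-bearing, donor-substituted terminus of a vinylogous ester in a 7-endo mode, against simple reduction of the radical. C5 would be set by ring conformation only. The C3 ketone must later be reduced with the right facial sense in the presence of the enone. The enantiopure cage precursor A4 is itself a long, unspecified synthesis.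
- Comparison: the chosen plan sets against the shorter closure a far simpler precursor, a known key reaction, and control of C5 by directed hydride delivery.

**Alternative 3: enamine α,α′-annulation of a prochiral cyclobutanone.**
- Cut: C8–C9 and C1–C11.
- Forward: the chiral pyrrolidine enamine of cyclobutanone A6 would react with an α,β-unsaturated C4 acid chloride by conjugate C-alkylation and then C-acylation at the other α-carbon, giving dione A7.
- Merits: the route is convergent. The C11 carbonyl and the C9 methyl are in place directly, whereas the chosen plan needs an alkene shift and an allylic oxidation. C3 is at the aldehyde level, ready for an aldol.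
- Weak points: the annulation is established for enamines of five- and six-membered ketones. Here the second bond must bridge the 1,3-positions of a four-membered ring and places two carbonyls on the strained skeleton. Cyclobutanone enamines form reluctantly. The choice between methyl and dimethoxymethyl at C2 is between groups of similar size. The C9=C10 unsaturation and the whole C6–C7 construction remain to be done.
- Comparison: Alternative 3 is shorter on paper to the oxygenated six-membered ring. The chosen plan sets against it a key step of a known reaction class and a C2 configuration fixed by alkene geometry.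

Key step: step 10

Assumption: the enantiomer of Ipc2BCl is taken to be the one that directs the methyl ketone enolate to the Re face of enal 6 (giving 8R).

## Route

Step 1
Reactants: 1 3-hydroxy-3-methylbutan-2-one; 2 benzoyl chloride
Product: 3 2-methyl-3-oxobutan-2-yl benzoate
Conditions: BzCl (1.2 equiv), pyridine, DMAP (0.1 equiv), CH2Cl2, 0 °C → 40 °C
Reagents that add atoms: benzoyl chloride (2), O=C(Cl)c1ccccc1
Why: DMAP-catalysed O-acylation of a tertiary α-ketol. The ketone keeps one enolisable position (the methyl), and the benzoate later serves as the leaving group that fixes the enolate at C6.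

Step 2
Reactants: 4 geranyl acetate
Product: 5 (2E,6E)-8-hydroxy-3,7-dimethylocta-2,6-dien-1-yl acetate
Conditions: SeO2 (0.3 equiv), t-BuOOH (70% aq., 3 equiv), salicylic acid (0.1 equiv), CH2Cl2, rt
Reagents that add atoms: selenium dioxide, O=[Se]=O (oxygen carrier); tert-butyl hydroperoxide, CC(C)(C)OO (terminal oxidant)
Why: SeO2 allylic hydroxylation (ene reaction, then [2,3]-shift) attacks the E methyl of the electron-richer terminal alkene; the other alkene is deactivated by the allylic acetate. Any aldehyde 6 formed by over-oxidation is carried into step 3.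

Step 3
Reactants: 5 (2E,6E)-8-hydroxy-3,7-dimethylocta-2,6-dien-1-yl acetate
Product: 6 (2E,6E)-3,7-dimethyl-8-oxoocta-2,6-dien-1-yl acetate
Conditions: MnO2 (15 equiv), CH2Cl2, rt
Reagents that add atoms: none
Why: MnO2 oxidises the allylic alcohol to the E enal without touching the acetate or the alkenes.

Step 4
Reactants: 3 2-methyl-3-oxobutan-2-yl benzoate; 6 (2E,6E)-3,7-dimethyl-8-oxoocta-2,6-dien-1-yl acetate
Product: 9 (2E,6E,8R)-1-acetoxy-8-hydroxy-3,7,11-trimethyl-10-oxododeca-2,6-dien-11-yl benzoate, via boron enolate 7 (not isolated), via boron aldolate 8 (not isolated)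
Conditions: Ipc2BCl (1.5 equiv, its enantiomer chosen for the 8R alcohol), Et3N (1.8 equiv), Et2O, 0 °C; then 6, –78 → –20 °C; then MeOH, pH 7 buffer, 30% H2O2, 0 °C
Reagents that add atoms: none
Why: Enantioselective boron aldol reaction of a methyl ketone. Ketone 3 can only enolise at its methyl group, and the diisopinocampheylboron enolate 7 adds 1,2 to the enal through a chair-like six-membered transition state in which the isopinocampheyl ligands select the Re face, setting C3 of the target as 8R. Optical purity is to be checked on 9 (chiral HPLC or MTPA esters).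

Step 5
Reactants: 9 (2E,6E,8R)-1-acetoxy-8-hydroxy-3,7,11-trimethyl-10-oxododeca-2,6-dien-11-yl benzoate
Product: 10 (2E,6E,8R)-1-acetoxy-8-[(tert-butyldimethylsilyl)oxy]-3,7,11-trimethyl-10-oxododeca-2,6-dien-11-yl benzoate
Conditions: TBSOTf (1.3 equiv), 2,6-lutidine (2 equiv), CH2Cl2, –78 °C
Reagents that add atoms: tert-butyldimethylsilyl triflate, CC(C)(C)[Si](C)(C)OS(=O)(=O)C(F)(F)F
Why: Silylation of the secondary allylic alcohol at low temperature avoids dehydration of the β-hydroxy ketone. The silyl ether survives base, oxidants, acid chloride formation and hot amine.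

Step 6
Reactants: 10 (2E,6E,8R)-1-acetoxy-8-[(tert-butyldimethylsilyl)oxy]-3,7,11-trimethyl-10-oxododeca-2,6-dien-11-yl benzoate
Product: 11 (2E,6E,8R)-8-[(tert-butyldimethylsilyl)oxy]-1-hydroxy-3,7,11-trimethyl-10-oxododeca-2,6-dien-11-yl benzoate
Conditions: K2CO3 (0.2 equiv), MeOH, 0 °C
Reagents that add atoms: none
Why: Zemplén-type transesterification. The primary allylic acetate is methanolysed far faster than the hindered tertiary benzoate, and catalytic base at 0 °C spares the β-silyloxy ketone.

Step 7
Reactants: 11 (2E,6E,8R)-8-[(tert-butyldimethylsilyl)oxy]-1-hydroxy-3,7,11-trimethyl-10-oxododeca-2,6-dien-11-yl benzoate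
Product: 12 (2E,6E,8R)-8-[(tert-butyldimethylsilyl)oxy]-3,7,11-trimethyl-1,10-dioxododeca-2,6-dien-11-yl benzoate
Conditions: MnO2 (15 equiv), CH2Cl2, rt
Reagents that add atoms: none
Why: Chemoselective MnO2 oxidation of the allylic alcohol to the E enal, as in geraniol to geranial.

Step 8
Reactants: 12 (2E,6E,8R)-8-[(tert-butyldimethylsilyl)oxy]-3,7,11-trimethyl-1,10-dioxododeca-2,6-dien-11-yl benzoate
Product: 13 (2E,6E,8R)-11-(benzoyloxy)-8-[(tert-butyldimethylsilyl)oxy]-3,7,11-trimethyl-10-oxododeca-2,6-dienoic acid
Conditions: NaClO2 (3 equiv), NaH2PO4 (3 equiv), 2-methylbut-2-ene (10 equiv), t-BuOH/H2O, 0 °C → rt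
Reagents that add atoms: sodium chlorite, [Na+].[O-]Cl=O
Why: Pinnick oxidation of the enal to the enoic acid. The alkene scavenger removes hypochlorite, so the trisubstituted alkenes and the silyl ether are not attacked.

Step 9
Reactants: 13 (2E,6E,8R)-11-(benzoyloxy)-8-[(tert-butyldimethylsilyl)oxy]-3,7,11-trimethyl-10-oxododeca-2,6-dienoic acid
Product: 14 (2E,6E,8R)-11-(benzoyloxy)-8-[(tert-butyldimethylsilyl)oxy]-3,7,11-trimethyl-10-oxododeca-2,6-dienoyl chloride
Conditions: (COCl)2 (1.5 equiv), DMF (cat.), CH2Cl2, 0 °C → rt; volatiles removed, used crude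
Reagents that add atoms: oxalyl chloride, O=C(Cl)C(Cl)=O
Why: Standard conversion of the acid to the acid chloride through the chloroiminium catalyst. The E geometry keeps the C9 methyl cis to the acyl group, where it is deprotonated in the next step.

Step 10
Reactants: 14 (2E,6E,8R)-11-(benzoyloxy)-8-[(tert-butyldimethylsilyl)oxy]-3,7,11-trimethyl-10-oxododeca-2,6-dienoyl chloride
Product: 16 (1R,5S,7S)-7-[(1R)-4-(benzoyloxy)-1-[(tert-butyldimethylsilyl)oxy]-4-methyl-3-oxopentyl]-7-methyl-2-methylidenebicyclo[3.1.1]heptan-6-one, via vinylketene 15 (not isolated)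
Conditions: Et3N (5 equiv), toluene, 110 °C; 14 in toluene added over 6 h (final 0.01 M), then 2 h
Reagents that add atoms: none
Why: Et3N removes HCl from 14 by 1,4-elimination through the C9 methyl to give vinylketene 15; its electrophilic carbon C7 bonds to the less substituted alkene carbon C1 while positive charge builds at tertiary C2, which then collapses onto the dienolate carbon C8 in an asynchronous [2+2] cycloaddition. The closest known reaction type is the thermal intramolecular [2+2] cycloaddition of vinylketenes, made from α,β-unsaturated acid chlorides and Et3N, with trisubstituted alkenes, which gives 7,7-disubstituted 2-methylidenebicyclo[3.1.1]heptan-6-ones. The six-membered ring closes when C7–C1 forms (6-exo attack on the alkene through the tether C9–C10–C11), and the cyclobutanone closes when C8 bonds to cationic C2, so both rings arise in one operation. The crossed rather than fused adduct follows from the tertiary character of C2 and the short tether. C1 and C8 form as a necessarily cis-bridged pair, and C2 follows from suprafacial addition to the E alkene, which puts the methyl over the C9–C11 bridge and the C3 chain toward C7. The one selectivity not fixed by mechanism is the face of the alkene relative to C3: allylic 1,3-strain is small here because C1 carries hydrogen cis to C3, so the expectation rests on a staggered transition state with hydrogen in the crowded inside position over the forming cyclobutanone, the C3–C4 bond anti to the forming C2–C8 bond as the better σ-donor to cationic C2, and the silyloxy group outside. The other cage diastereomer, which would arise with the C–O bond anti, is to be removed by chromatography; it does not affect optical purity. Slow addition at high dilution in boiling toluene offsets the lower nucleophilicity of the alkene caused by the allylic silyloxy group.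

Step 11
Reactants: 16 (1R,5S,7S)-7-[(1R)-4-(benzoyloxy)-1-[(tert-butyldimethylsilyl)oxy]-4-methyl-3-oxopentyl]-7-methyl-2-methylidenebicyclo[3.1.1]heptan-6-one
Product: 17 (1R,5S,7S)-7-[(1R)-4-(benzoyloxy)-1-[(tert-butyldimethylsilyl)oxy]-4-methyl-3-oxopentyl]-2,7-dimethylbicyclo[3.1.1]hept-2-en-6-one
Conditions: RhCl3·3H2O (5 mol%), EtOH, 70 °C
Reagents that add atoms: none
Why: Rhodium hydride addition–elimination moves the exocyclic alkene to the more stable trisubstituted ring position (the β-pinene to α-pinene relationship). Migration toward C8 is excluded because it would give a bridgehead alkene, and no stereocentre is touched.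

Step 12
Reactants: 17 (1R,5S,7S)-7-[(1R)-4-(benzoyloxy)-1-[(tert-butyldimethylsilyl)oxy]-4-methyl-3-oxopentyl]-2,7-dimethylbicyclo[3.1.1]hept-2-en-6-one
Product: 19 (1S,2S,3R,7S,8R)-3-[(tert-butyldimethylsilyl)oxy]-7-hydroxy-2,6,6,9-tetramethyltricyclo[5.4.0.0^2,8]undec-9-en-5-one, via samarium enolate 18 (not isolated)
Conditions: SmI2 (2.5 equiv), THF, –78 → –20 °C; sat. NH4Cl
Reagents that add atoms: none
Why: SmI2 cleaves the α-benzoyloxy ketone reductively to the samarium enolate 18, formed only at C6. Enolate 18 adds to the strained, non-enolisable C7 carbonyl in a Reformatsky-type intramolecular aldol reaction (7-enolendo-exo-trig). The tether reaches C7 only from the face turned toward C3, so the C7 hydroxyl is placed toward the C9–C11 bridge.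

Step 13
Reactants: 19 (1S,2S,3R,7S,8R)-3-[(tert-butyldimethylsilyl)oxy]-7-hydroxy-2,6,6,9-tetramethyltricyclo[5.4.0.0^2,8]undec-9-en-5-one
Product: 20 methyl (1S,2S,3R,7S,8R)-3-[(tert-butyldimethylsilyl)oxy]-2,6,6,9-tetramethyl-5-oxotricyclo[5.4.0.0^2,8]undec-9-en-7-yl oxalate
Conditions: ClC(O)CO2Me (3 equiv), pyridine, DMAP (0.5 equiv), CH2Cl2, 0 °C → rt
Reagents that add atoms: methyl chlorooxoacetate, COC(=O)C(Cl)=O
Why: The small, highly electrophilic oxalyl chloride acylates even hindered tertiary alcohols. The weakly basic conditions avoid retro-aldol cleavage, and the ester cannot eliminate because C7 has no β-hydrogen outside a bridgehead.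

Step 14
Reactants: 20 methyl (1S,2S,3R,7S,8R)-3-[(tert-butyldimethylsilyl)oxy]-2,6,6,9-tetramethyl-5-oxotricyclo[5.4.0.0^2,8]undec-9-en-7-yl oxalate
Product: 21 (1R,2S,3R,7R,8R)-3-[(tert-butyldimethylsilyl)oxy]-2,6,6,9-tetramethyltricyclo[5.4.0.0^2,8]undec-9-en-5-one
Conditions: Bu3SnH (3 equiv, 0.5 M), (PhSe)2 (0.1 equiv), AIBN (0.2 equiv), toluene, 100 °C
Reagents that add atoms: none
Why: Barton–McCombie-type radical deoxygenation of a tertiary methyl oxalate: the stannyl radical adds to the oxalate and C7–O homolysis gives the cyclobutyl radical. Benzeneselenol formed in situ transfers hydrogen faster than the radical can attack the C5 carbonyl (1,2-acyl shift). The bridge holds C6 on one face, so hydrogen enters from the C9–C11 side and C7 has the target configuration.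

Step 15
Reactants: 21 (1R,2S,3R,7R,8R)-3-[(tert-butyldimethylsilyl)oxy]-2,6,6,9-tetramethyltricyclo[5.4.0.0^2,8]undec-9-en-5-one
Product: 22 (1R,2R,3R,7S,8R)-3-[(tert-butyldimethylsilyl)oxy]-2,6,6,9-tetramethyltricyclo[5.4.0.0^2,8]undec-9-ene-5,11-dione
Conditions: Rh2(cap)4 (dirhodium tetrakis(caprolactamate), 1 mol%), t-BuOOH (70% aq., 5 equiv), K2CO3 (0.5 equiv), CH2Cl2, rt
Reagents that add atoms: tert-butyl hydroperoxide, CC(C)(C)OO
Why: Allylic C–H oxidation by tert-butylperoxyl radicals at the only secondary allylic position, the ring methylene C11, gives the conjugated enone as in the α-pinene to verbenone oxidation. The ketone and silyl ether are inert, and the enone makes the vinylcyclobutane less acid-sensitive.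

Step 16
Reactants: 22 (1R,2R,3R,7S,8R)-3-[(tert-butyldimethylsilyl)oxy]-2,6,6,9-tetramethyltricyclo[5.4.0.0^2,8]undec-9-ene-5,11-dione
Product: 23 (1R,2R,3R,7S,8R)-3-hydroxy-2,6,6,9-tetramethyltricyclo[5.4.0.0^2,8]undec-9-ene-5,11-dione
Conditions: HF·pyridine, pyridine, THF, 0 °C → rt
Reagents that add atoms: none
Why: Fluoride cleavage of the silyl ether under buffered, non-basic conditions frees the C3 hydroxyl without retro-aldol cleavage or dehydration of the β-hydroxy ketone.

Step 17
Reactants: 23 (1R,2R,3R,7S,8R)-3-hydroxy-2,6,6,9-tetramethyltricyclo[5.4.0.0^2,8]undec-9-ene-5,11-dione; 24 3-methylbut-2-enal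
Product: 26 (1R,2R,3R,5R,7S,8R)-5-hydroxy-2,6,6,9-tetramethyl-11-oxotricyclo[5.4.0.0^2,8]undec-9-en-3-yl 3-methylbut-2-enoate, via hemiacetal 25 (not isolated)
Conditions: 24 (6 equiv), SmI2 (0.3 equiv, added to 24 first), THF, –10 °C
Reagents that add atoms: 3-methylbut-2-enal (24), CC(C)=CC=O
Why: Evans–Tishchenko reduction. Trivalent samarium formed from SmI2 and the aldehyde binds the hemiacetal 25 and the C5 carbonyl, and the hemiacetal hydrogen shifts as hydride through a six-membered transition state to the C5 face syn to O3. This gives the 5R alcohol trans to the C3 oxygen and leaves the acyl group on O3 as the senecioate. The C11 enone is not in a 1,3-relationship to O3 and is less electrophilic, and the trans ring geometry disfavours acyl migration.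

Step 18
Reactants: 26 (1R,2R,3R,5R,7S,8R)-5-hydroxy-2,6,6,9-tetramethyl-11-oxotricyclo[5.4.0.0^2,8]undec-9-en-3-yl 3-methylbut-2-enoate; 27 3-methylbutanoyl chloride
Product: 28 (1R,2R,3R,5R,7S,8R)-2,6,6,9-tetramethyl-3-[(3-methylbut-2-enoyl)oxy]-11-oxotricyclo[5.4.0.0^2,8]undec-9-en-5-yl 3-methylbutanoate
Conditions: 27 (3 equiv), DMAP (0.5 equiv), pyridine, CH2Cl2, 0 → 40 °C
Reagents that add atoms: 3-methylbutanoyl chloride (27), CC(C)CC(Cl)=O
Why: DMAP-catalysed acylation of the one remaining hydroxyl, with retention at C5, completes the target.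

## Compound list

1 | 3-hydroxy-3-methylbutan-2-one | CC(=O)C(C)(C)O | starting material
2 | benzoyl chloride | O=C(Cl)c1ccccc1 | starting material
3 | 2-methyl-3-oxobutan-2-yl benzoate | CC(=O)C(C)(C)OC(=O)c1ccccc1 | intermediate
4 | geranyl acetate, (2E)-3,7-dimethylocta-2,6-dien-1-yl acetate | CC(C)=CCC/C(C)=C/COC(C)=O | starting material
5 | (2E,6E)-8-hydroxy-3,7-dimethylocta-2,6-dien-1-yl acetate | CC(=O)OC/C=C(C)/CC/C=C(C)/CO | intermediate
6 | (2E,6E)-3,7-dimethyl-8-oxoocta-2,6-dien-1-yl acetate | CC(=O)OC/C=C(C)/CC/C=C(C)/C=O | intermediate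
7 | boron enolate of 3, 3-{[bis(isopinocampheyl)boranyl]oxy}-2-methylbut-3-en-2-yl benzoate (ligands from Ipc2BCl, their stereochemistry not shown here or in 8) | C=C(OB(C1CC2CC(C1C)C2(C)C)C3CC4CC(C3C)C4(C)C)C(C)(C)OC(=O)c5ccccc5 | intermediate (not isolated)
8 | boron aldolate, O8-bis(isopinocampheyl)boranyl derivative of 9 (8R) | CC(=O)OC/C=C(C)/CC/C=C(C)/[C@H](OB(C1CC2CC(C1C)C2(C)C)C3CC4CC(C3C)C4(C)C)CC(=O)C(C)(C)OC(=O)c5ccccc5 | intermediate (not isolated)
9 | (2E,6E,8R)-1-acetoxy-8-hydroxy-3,7,11-trimethyl-10-oxododeca-2,6-dien-11-yl benzoate | CC(=O)OC/C=C(C)/CC/C=C(C)/[C@H](O)CC(=O)C(C)(C)OC(=O)c1ccccc1 | intermediate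
10 | (2E,6E,8R)-1-acetoxy-8-[(tert-butyldimethylsilyl)oxy]-3,7,11-trimethyl-10-oxododeca-2,6-dien-11-yl benzoate | CC(=O)OC/C=C(C)/CC/C=C(C)/[C@H](O[Si](C)(C)C(C)(C)C)CC(=O)C(C)(C)OC(=O)c1ccccc1 | intermediate
11 | (2E,6E,8R)-8-[(tert-butyldimethylsilyl)oxy]-1-hydroxy-3,7,11-trimethyl-10-oxododeca-2,6-dien-11-yl benzoate | OC/C=C(C)/CC/C=C(C)/[C@H](O[Si](C)(C)C(C)(C)C)CC(=O)C(C)(C)OC(=O)c1ccccc1 | intermediate
12 | (2E,6E,8R)-8-[(tert-butyldimethylsilyl)oxy]-3,7,11-trimethyl-1,10-dioxododeca-2,6-dien-11-yl benzoate | O=C/C=C(C)/CC/C=C(C)/[C@H](O[Si](C)(C)C(C)(C)C)CC(=O)C(C)(C)OC(=O)c1ccccc1 | intermediate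
13 | (2E,6E,8R)-11-(benzoyloxy)-8-[(tert-butyldimethylsilyl)oxy]-3,7,11-trimethyl-10-oxododeca-2,6-dienoic acid | OC(=O)/C=C(C)/CC/C=C(C)/[C@H](O[Si](C)(C)C(C)(C)C)CC(=O)C(C)(C)OC(=O)c1ccccc1 | intermediate
14 | (2E,6E,8R)-11-(benzoyloxy)-8-[(tert-butyldimethylsilyl)oxy]-3,7,11-trimethyl-10-oxododeca-2,6-dienoyl chloride (precursor of the key step) | O=C(Cl)/C=C(C)/CC/C=C(C)/[C@H](O[Si](C)(C)C(C)(C)C)CC(=O)C(C)(C)OC(=O)c1ccccc1 | intermediate
15 | vinylketene, (6E,8R)-11-(benzoyloxy)-8-[(tert-butyldimethylsilyl)oxy]-7,11-dimethyl-3-methylidene-10-oxododeca-1,6-dien-1-one | O=C=CC(=C)CC/C=C(C)/[C@H](O[Si](C)(C)C(C)(C)C)CC(=O)C(C)(C)OC(=O)c1ccccc1 | intermediate (not isolated)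
16 | (1R,5S,7S)-7-[(1R)-4-(benzoyloxy)-1-[(tert-butyldimethylsilyl)oxy]-4-methyl-3-oxopentyl]-7-methyl-2-methylidenebicyclo[3.1.1]heptan-6-one (product of the key step; side chain on the face of C7 away from C2–C4, methyl over C2–C4) | CC(C)(OC(=O)c1ccccc1)C(=O)C[C@@H](O[Si](C)(C)C(C)(C)C)[C@@]1(C)[C@@H]2CCC(=C)[C@H]1C2=O | intermediate
17 | (1R,5S,7S)-7-[(1R)-4-(benzoyloxy)-1-[(tert-butyldimethylsilyl)oxy]-4-methyl-3-oxopentyl]-2,7-dimethylbicyclo[3.1.1]hept-2-en-6-one | CC(C)(OC(=O)c1ccccc1)C(=O)C[C@@H](O[Si](C)(C)C(C)(C)C)[C@@]1(C)[C@@H]2CC=C(C)[C@H]1C2=O | intermediate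
18 | samarium enolate of 17 (C5–O–SmI2, C5=C6, benzoate lost) | CC(C)=C(O[Sm](I)I)C[C@@H](O[Si](C)(C)C(C)(C)C)[C@@]1(C)[C@@H]2CC=C(C)[C@H]1C2=O | intermediate (not isolated)
19 | (1S,2S,3R,7S,8R)-3-[(tert-butyldimethylsilyl)oxy]-7-hydroxy-2,6,6,9-tetramethyltricyclo[5.4.0.0^2,8]undec-9-en-5-one (C7 hydroxyl toward the C9–C11 bridge) | CC(C)(C)[Si](C)(C)O[C@@H]1CC(=O)C(C)(C)[C@]2(O)[C@H]3CC=C(C)[C@@H]2[C@]31C | intermediate
20 | methyl (1S,2S,3R,7S,8R)-3-[(tert-butyldimethylsilyl)oxy]-2,6,6,9-tetramethyl-5-oxotricyclo[5.4.0.0^2,8]undec-9-en-7-yl oxalate | CC(C)(C)[Si](C)(C)O[C@@H]1CC(=O)C(C)(C)[C@]2(OC(=O)C(=O)OC)[C@H]3CC=C(C)[C@@H]2[C@]31C | intermediate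
21 | (1R,2S,3R,7R,8R)-3-[(tert-butyldimethylsilyl)oxy]-2,6,6,9-tetramethyltricyclo[5.4.0.0^2,8]undec-9-en-5-one | CC(C)(C)[Si](C)(C)O[C@@H]1CC(=O)C(C)(C)[C@@H]2[C@H]3CC=C(C)[C@@H]2[C@]31C | intermediate
22 | (1R,2R,3R,7S,8R)-3-[(tert-butyldimethylsilyl)oxy]-2,6,6,9-tetramethyltricyclo[5.4.0.0^2,8]undec-9-ene-5,11-dione | CC(C)(C)[Si](C)(C)O[C@@H]1CC(=O)C(C)(C)[C@@H]2[C@H]3C(=O)C=C(C)[C@@H]2[C@]31C | intermediate
23 | (1R,2R,3R,7S,8R)-3-hydroxy-2,6,6,9-tetramethyltricyclo[5.4.0.0^2,8]undec-9-ene-5,11-dione | O[C@@H]1CC(=O)C(C)(C)[C@@H]2[C@H]3C(=O)C=C(C)[C@@H]2[C@]31C | intermediate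
24 | 3-methylbut-2-enal | CC(C)=CC=O | starting material
25 | hemiacetal of 23 with 24 at O3 (hemiacetal carbon not defined) | CC(C)=CC(O)O[C@@H]1CC(=O)C(C)(C)[C@@H]2[C@H]3C(=O)C=C(C)[C@@H]2[C@]31C | intermediate (not isolated)
26 | (1R,2R,3R,5R,7S,8R)-5-hydroxy-2,6,6,9-tetramethyl-11-oxotricyclo[5.4.0.0^2,8]undec-9-en-3-yl 3-methylbut-2-enoate | CC(C)=CC(=O)O[C@@H]1C[C@@H](O)C(C)(C)[C@@H]2[C@H]3C(=O)C=C(C)[C@@H]2[C@]31C | intermediate
27 | 3-methylbutanoyl chloride | CC(C)CC(Cl)=O | starting material
28 | (1R,2R,3R,5R,7S,8R)-2,6,6,9-tetramethyl-3-[(3-methylbut-2-enoyl)oxy]-11-oxotricyclo[5.4.0.0^2,8]undec-9-en-5-yl 3-methylbutanoate (CNP0335239.1) | CC(C)=CC(=O)O[C@@H]1C[C@@H](OC(=O)CC(C)C)C(C)(C)[C@@H]2[C@H]3C(=O)C=C(C)[C@@H]2[C@]31C | target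

## Step count and risks

Total step count: 18. Longest linear sequence: 17 steps (geranyl acetate 4 to 28, steps 2–18); step 1 is a one-step side branch to ketone 3.

Least certain steps:

**Step 10 (key step).**
- What may go wrong: poor or even reversed discrimination between the two alkene faces, because the controlling centre C3 is acyclic and a transition state with the C–O bond anti competes with the chain-anti one. This costs throughput but not optical purity. Slow addition to the deactivated alkene may also allow oligomerisation of 15, or loss of silanol from the β-silyloxy ketone in hot amine.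
- Fallback: it sets out from 14 and comes back at 16. The same two bonds are formed in a Lewis-acid-promoted, stepwise cationic mode. Ketene 15 is generated with Et3N in CH2Cl2 at room temperature and treated at –78 °C with EtAlCl2. Coordination to the ketene oxygen raises the charge at C2 in the transition state, which favours the chain-anti arrangement, and the low temperature removes the thermal side reactions. This fallback makes no new compound (entry F0).

**Step 12.**
- What may go wrong: protonation of the samarium enolate or retro-aldol reversal instead of ring closure, because two fully substituted carbons are joined in a seven-membered ring.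
- Fallback: it sets out from 17 and comes back at 19. The enolate from SmI2 is trapped with Me3SiCl as the trimethylsilyl enol ether F1, and the ring is closed by a Mukaiyama aldol reaction with TiCl4 in CH2Cl2 at –78 °C. Activation of the cyclobutanone by the Lewis acid and the chelated titanium aldolate drive the closure forward.

**Step 14.**
- What may go wrong: inefficient chain propagation at the hindered, strained C7 (slow fragmentation of the stannyl adduct), and rearrangement of the C7 radical by 1,2-acyl shift if hydrogen transfer is slow.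
- Fallback: it sets out from 19 and comes back at 21. Alcohol 19 is converted with oxalyl chloride into the chlorooxoacetate F2 and then, with the sodium salt of N-hydroxypyridine-2-thione, into the mixed oxalate thiohydroxamate F3. Heating or irradiating F3 in the presence of excess tert-butanethiol releases the C7 radical by double decarboxylation, without tin. The radical precursor and chain carrier are different, and C–O cleavage is driven by loss of two molecules of CO2.

**Step 17.**
- What may go wrong: the conjugated aldehyde may be a poor hydride donor, so that hemiacetal formation without reduction, retro-aldol opening of 23, or acyl migration take over.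
- Fallback: it sets out from 23 and 24 and comes back at 28. Benzeneselenol is added to 24 to give the saturated aldehyde 3-methyl-3-(phenylselanyl)butanal F4, which belongs to the aldehyde class that works best in the Evans–Tishchenko reduction. Its reaction with 23 gives the C3 selenoester with a free C5 hydroxyl F5. Acylation with 27 gives the diester F6, and oxidation with H2O2 followed by selenoxide elimination unmasks the senecioate to give 28.

**Step 4.**
- What may go wrong: incomplete enantioselection, which would persist to the end because the minor antipode runs through the same sequence.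
- Fallback: it sets out from 3 and comes back at 9. Ketone 3 is converted with Me3SiOTf and Et3N into the trimethylsilyl enol ether F7. F7 is added to 6 in a catalytic enantioselective Mukaiyama aldol reaction with SiCl4 activated by a chiral BINAM-derived bisphosphoramide (CH2Cl2, –78 °C), a method suited to conjugated aldehydes. The catalyst antipode is chosen for Re-face addition.

## Further compounds

F0 | step 10 | none | none
F1 | step 12 | (1R,5S,7S)-7-[(1R)-1-[(tert-butyldimethylsilyl)oxy]-4-methyl-3-[(trimethylsilyl)oxy]pent-3-en-1-yl]-2,7-dimethylbicyclo[3.1.1]hept-2-en-6-one | CC(C)=C(O[Si](C)(C)C)C[C@@H](O[Si](C)(C)C(C)(C)C)[C@@]1(C)[C@@H]2CC=C(C)[C@H]1C2=O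
F2 | step 14 | (1S,2S,3R,7S,8R)-3-[(tert-butyldimethylsilyl)oxy]-2,6,6,9-tetramethyl-5-oxotricyclo[5.4.0.0^2,8]undec-9-en-7-yl chlorooxoacetate | CC(C)(C)[Si](C)(C)O[C@@H]1CC(=O)C(C)(C)[C@]2(OC(=O)C(Cl)=O)[C@H]3CC=C(C)[C@@H]2[C@]31C
F3 | step 14 | (1S,2S,3R,7S,8R)-3-[(tert-butyldimethylsilyl)oxy]-2,6,6,9-tetramethyl-5-oxotricyclo[5.4.0.0^2,8]undec-9-en-7-yl 2-thioxopyridin-1(2H)-yl oxalate | CC(C)(C)[Si](C)(C)O[C@@H]1CC(=O)C(C)(C)[C@]2(OC(=O)C(=O)ON4C=CC=CC4=S)[C@H]3CC=C(C)[C@@H]2[C@]31C
F4 | step 17 | 3-methyl-3-(phenylselanyl)butanal | CC(C)(CC=O)[Se]c1ccccc1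
F5 | step 17 | (1R,2R,3R,5R,7S,8R)-5-hydroxy-2,6,6,9-tetramethyl-11-oxotricyclo[5.4.0.0^2,8]undec-9-en-3-yl 3-methyl-3-(phenylselanyl)butanoate | CC(C)(CC(=O)O[C@@H]1C[C@@H](O)C(C)(C)[C@@H]2[C@H]3C(=O)C=C(C)[C@@H]2[C@]31C)[Se]c4ccccc4
F6 | step 17 | (1R,2R,3R,5R,7S,8R)-2,6,6,9-tetramethyl-5-[(3-methylbutanoyl)oxy]-11-oxotricyclo[5.4.0.0^2,8]undec-9-en-3-yl 3-methyl-3-(phenylselanyl)butanoate | CC(C)(CC(=O)O[C@@H]1C[C@@H](OC(=O)CC(C)C)C(C)(C)[C@@H]2[C@H]3C(=O)C=C(C)[C@@H]2[C@]31C)[Se]c4ccccc4
F7 | step 4 | 2-methyl-3-[(trimethylsilyl)oxy]but-3-en-2-yl benzoate | C=C(O[Si](C)(C)C)C(C)(C)OC(=O)c1ccccc1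
A1 | alternative 1 | (1S,5S)-verbenone, 4,6,6-trimethylbicyclo[3.1.1]hept-3-en-2-one | O=C1C=C(C)[C@@H]2C[C@H]1C2(C)C
A2 | alternative 1 | (1R,5S)-chrysanthenone, 2,7,7-trimethylbicyclo[3.1.1]hept-2-en-6-one | O=C1[C@H]2CC=C(C)[C@@H]1C2(C)C
A3 | alternative 1 | tricyclic diethyl oxasilinane bridging the C7 oxygen and C3 | C1[Si](CC)(CC)O[C@@H]2[C@H]3CC=C(C)[C@@H]2[C@]31C
A4 | alternative 2 | N-hydroxyphthalimide ester of the C6 acid carrying the (E)-3-[(4-methoxybenzyl)oxy]acryloyl group on C2 | O=C(ON1C(=O)c2ccccc2C1=O)C(C)(C)[C@@H]3[C@H]4C(=O)C=C(C)[C@@H]3[C@@]4(C)C(=O)/C=C/OCc5ccc(OC)cc5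
A5 | alternative 2 | tricyclic 3,11-diketone with C5 4-methoxybenzyl ether | O=C1C[C@@H](OCc2ccc(OC)cc2)C(C)(C)[C@@H]3[C@H]4C(=O)C=C(C)[C@@H]3[C@]41C
A6 | alternative 3 | 3-(dimethoxymethyl)-3-methylcyclobutan-1-one | COC(OC)C1(C)CC(=O)C1
A7 | alternative 3 | 7-(dimethoxymethyl)-4,7-dimethylbicyclo[3.1.1]heptane-2,6-dione | O=C1[C@H]2C(=O)CC(C)[C@@H]1[C@@]2(C)C(OC)OC
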